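The numbers of this flask come from no measurement; the rest is arithmetic.

Each Z that meets J removes one of each, and Q and L each supply one of them, so one difference holds still once the whole charge is in.

| flask | Q | L | time | remark |
|---|---|---|---|---|
| west | 1.5 M | 1.65 M | 15 min | everything together in a closed stirred flask, run for 15 min |
| south-west | 1.5 M (fed, over 12.0 min) | 1.65 M | 15 min | a stirred flask in which Q is dosed at a steady rate over 12.0 min without added volume, worked up at 15 min |
| east | 1.5 M | 1.65 M (fed, over 12.0 min) | 15 min | a stirred flask in which L is dosed at a steady rate over 12.0 min without added volume, worked up at 15 min |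
| north-east | 1.5 M | 1.65 M |  | a single well-mixed tank run continuously and read at steady state, 15 min in it on average |

    L → J (k1 = 0.072 s⁻¹)
    Z.J ⇌ G (K2 = 0.68, k2 = 0.049 s⁻¹)
    Z.J → D (k3 = 3.3 × 10⁻⁴ s⁻¹)
    Z + J → Z.J (k4 = 0.0061 L mol⁻¹ s⁻¹)
    Q → Z (k5 = 0.014 s⁻¹)

* order of the set-ups by the amount of Z at the outlet or at the end, in percent of the Q put in, highest first (west / south-west / east / north-east)
* amount of Z at the outlet or at the end, in percent of the Q put in, west
* amount of Z at the outlet or at the end, in percent of the Q put in, south-west
* amount of Z at the outlet or at the end, in percent of the Q put in, east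
* amount of Z at the outlet or at the end, in percent of the Q put in, north-east

- the stated concentrations are those of everything mixed, before any reaction; amounts are the same in each set-up
- the feed brings no volume worth counting
- run time (west): 15 min

Once all was charged, c(L) + c(J) − c(Q) − c(Z) stayed at 0.150 M; I called this the excess. In west the half-lives of L and Q, 0.16 min and 0.83 min, were short beside 15 min, so c(J) soon equalled c(Z) plus the excess. The ratio c(Z)/c(J) then fell exponentially at 0.0061 L mol⁻¹ s⁻¹ times the excess, 0.0549 min⁻¹.

For a lower bound on west I put all Z and J in at zero time, which left 6.64 % of Q as Z. For an upper bound I held Z and J apart for 5 half-lives of Q, 4.13 min, which left 10.0 %. Shifting the clock by the mean lives of Q and L instead gave my figure, 7.59 %.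

Shifting to the middle of the dosing plus the dosed reagent's mean life gave 14.5 % for south-west and 12.8 % for east, which I kept as rough figures, not bounds, for the excess stands at its value from the end of the feed on.

The north-east tank needed no clock. With c(Q) = 0.110 M and c(L) = 0.0251 M, c(J) was c(Z) plus 0.235 M, and the balance on Z gave a quadratic with root 22.4 %.

The forecast, holding that “G and D only act as sinks and can be ignored”, gave north-east > south-west > east > west, with 7.7 % for west, inside my bracket, then 19.7 %, 16.5 % and 22.4 % for south-west, east and north-east.

The simulation gave north-east > south-west > east > west: west 7.73 %, south-west 19.7 %, east 16.6 %, north-east 22.4 %.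

West at 15.0 min held c(J) = 0.266 M against c(Z) = 0.116 M, a difference of 0.150 M, which is the excess. The neighbouring flask, west with 0.41 M of L, lowered the excess by 1.24 M to −1.09 M, which made L the limiting reagent. Z then had to stand above J by that amount, 72.7 % of the Q put in. That flask read 72.8 % as Z at 15.0 min, with c(J) at 0.00126 M.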